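**Plan**

- Retrosynthesis: the last cut removes the 19 O–CH3 bonds. Before that, ring B and then ring D are each opened at two C–C bonds, C3–C4 and C5–C6 (C1 is the ring carbon whose aryloxy group has two ortho hydrogens). The E–O–F, F–O–G and G–O–H ethers are cut at the aryl carbons of rings F (twice) and H, which carry at most one ortho substituent.
- Enabling feature: rings B and D carry oxygen at C1, C3 and C5 (aryloxy, hydroxyl, hydroxyl) plus a second aryloxy group at C4, and their ether oxygens sit on the crowded carbons of rings A, C and E. A β-aryloxycrotonate supplies C1, C2, C3 and C6 and an aryloxyacetate supplies C4 and C5, so the crowded C–O bonds are made beforehand at an alkyne carbon or a CH2Br carbon.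
- Forward: 3,4,5-trimethoxyphenol gives one salicylaldehyde that serves rings C, E and G. Ring D is folded first (rings C–D–E), a ring F–G–H bromide made by two copper couplings is joined to ring E, and ring B is then folded between ring C and a ring A crotonate. BBr3 ends the route.
- Stereochemistry: the target has no stereocentre. The (E)-geometry of the two crotonates is set under equilibrating oxa-Michael conditions and vanishes on aromatisation.

Key step: step 8

Remark: the acyclic keto enoates 13 and 31 exist in the flask as delocalised enolates; they are drawn as the neutral (E)-isomers.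

**Route**

Step 1
Reactants: 1 3,4,5-trimethoxyphenol
Product: 2 6-hydroxy-2,3,4-trimethoxybenzaldehyde
Conditions: MgCl2, Et3N, (CH2O)n, MeCN, reflux; aq. HCl work-up
Reagents that add atoms: paraformaldehyde (as formaldehyde), C=O
Why: Magnesium phenoxide-directed ortho-formylation (Casnati–Skattebøl reaction) can only strike the two equivalent positions ortho to the hydroxyl, because the para position carries a methoxy group.

Step 2
Reactants: 2 6-hydroxy-2,3,4-trimethoxybenzaldehyde
Product: 3 6-(benzyloxy)-2,3,4-trimethoxybenzaldehyde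
Conditions: BnBr, K2CO3, DMF, 60 °C
Reagents that add atoms: benzyl bromide, BrCc1ccccc1
Why: Williamson ether synthesis on the acidic salicylaldehyde hydroxyl masks the oxygen that becomes the outer ether oxygen of rings C and G.

Step 3
Reactants: 3 6-(benzyloxy)-2,3,4-trimethoxybenzaldehyde
Product: 5 6-(benzyloxy)-2,3,4-trimethoxyphenol, via aryl formate 4 (not isolated)
Conditions: mCPBA, CH2Cl2, 0 °C to rt; then K2CO3 (cat.), MeOH, rt
Reagents that add atoms: mCPBA, OOC(=O)c1cccc(Cl)c1
Why: Baeyer–Villiger oxidation (Dakin type) proceeds with aryl migration because two ortho alkoxy groups and a para methoxy group enrich the ring, and the formate is then transesterified to the hindered phenol.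

Step 4
Reactants: 5 6-(benzyloxy)-2,3,4-trimethoxyphenol; 6 methyl but-2-ynoate
Product: 7 methyl (E)-3-[6-(benzyloxy)-2,3,4-trimethoxyphenoxy]but-2-enoate
Conditions: 6 (1.5 equiv), K2CO3 (0.3 equiv), DMF, 80 °C
Reagents that add atoms: none
Why: Base-catalysed oxa-Michael addition of the 2,6-disubstituted phenoxide to the unhindered alkyne carbon is reversible and should settle on the (E)-enol ether, in which the methyl group is cis to the ester.

Step 5
Reactants: 2 6-hydroxy-2,3,4-trimethoxybenzaldehyde
Product: 8 2,3,4-trimethoxy-6-(methoxymethoxy)benzaldehyde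
Conditions: MOMCl, K2CO3, DMF, 0 °C to rt
Reagents that add atoms: chloromethyl methyl ether, COCCl
Why: Acetal protection (MOM ether) of the phenol gives a group that survives peracid, amide base and methoxide and is later removed by acid alone, so neither an oxidant nor hydrogen touches the electron-rich rings or the benzyl ether.

Step 6
Reactants: 8 2,3,4-trimethoxy-6-(methoxymethoxy)benzaldehyde
Product: 10 2,3,4-trimethoxy-6-(methoxymethoxy)phenol, via aryl formate 9 (not isolated)
Conditions: mCPBA, CH2Cl2, 0 °C to rt; then K2CO3 (cat.), MeOH, rt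
Reagents that add atoms: mCPBA, OOC(=O)c1cccc(Cl)c1
Why: The same Baeyer–Villiger oxidation and formate methanolysis as in step 3 apply, and the acetal tolerates the weakly acidic peracid medium.

Step 7
Reactants: 10 2,3,4-trimethoxy-6-(methoxymethoxy)phenol; 11 methyl bromoacetate
Product: 12 methyl 2-[2,3,4-trimethoxy-6-(methoxymethoxy)phenoxy]acetate
Conditions: K2CO3, acetone, reflux
Reagents that add atoms: none
Why: Williamson alkylation with a primary α-bromo ester attaches the crowded inner oxygen of ring E to an sp3 carbon, where the two ortho substituents do not matter.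

Step 8
Reactants: 7 methyl (E)-3-[6-(benzyloxy)-2,3,4-trimethoxyphenoxy]but-2-enoate; 12 methyl 2-[2,3,4-trimethoxy-6-(methoxymethoxy)phenoxy]acetate
Product: 14 5-[6-(benzyloxy)-2,3,4-trimethoxyphenoxy]-2-[2,3,4-trimethoxy-6-(methoxymethoxy)phenoxy]benzene-1,3-diol, via keto enoate 13 (not isolated)
Conditions: 7 (2.3 equiv), LiN(i-Pr)2 (2.3 equiv), THF, −78 °C; 12 (1 equiv), −78 to 0 °C; then NaOMe (6 equiv), MeOH, 60 °C; AcOH, H2O
Reagents that add atoms: none
Why: LiN(i-Pr)2 removes a γ-proton from the methyl group of 7, which lies cis to the ester, and the dienolate adds through its γ-carbon to the ester of 12 with loss of methoxide (crossed Claisen condensation), giving 13 as a doubly stabilised enolate that consumes the second equivalent of dienolate. In NaOMe/MeOH the enolates equilibrate, the carbon bearing the ring E aryloxy group attacks the enoate ester carbonyl in a 6-exo-trig Dieckmann closure, methoxide leaves and the ring tautomerises to the resorcinol, whose phenoxide makes the sequence irreversible. The closest known reactions are γ-acylations of β-alkoxycrotonate dienolates and the base-induced conversion of 3,5-dioxo esters or 4-alkoxy-2-pyranones into phloroglucinol-type phenols. No stereocentre is formed. The step needs γ- rather than α-acylation, which the conjugated product and the shielded α-carbon favour, and closure through carbon rather than enolate oxygen, which is secured because methoxide reopens any 2-pyranone whereas aromatisation cannot revert. Both crowded ethers of ring D are thus in place without any aryl–oxygen coupling.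

Step 9
Reactants: 14 ring C–D–E resorcinol
Product: 15 1-(benzyloxy)-2-{3,5-dimethoxy-4-[2,3,4-trimethoxy-6-(methoxymethoxy)phenoxy]phenoxy}-3,4,5-trimethoxybenzene
Conditions: MeI, K2CO3, DMF, rt
Reagents that add atoms: iodomethane, CI
Why: Williamson methylation caps the two ring D phenols so that the later phenoxide arylation, alkylation and enolate steps engage only the intended oxygen.

Step 10
Reactants: 15 ring C–D–E benzyl MOM diether
Product: 16 2-{4-[6-(benzyloxy)-2,3,4-trimethoxyphenoxy]-2,6-dimethoxyphenoxy}-3,4,5-trimethoxyphenol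
Conditions: HCl (cat.), MeOH, 45 °C
Reagents that add atoms: none
Why: Acid-catalysed acetal exchange with methanol removes the MOM group while benzyl, methyl and diaryl ethers are inert.

Step 11
Reactants: 5 6-(benzyloxy)-2,3,4-trimethoxyphenol; 17 5-iodo-1,2,3-trimethoxybenzene
Product: 18 1-(benzyloxy)-3,4,5-trimethoxy-2-(3,4,5-trimethoxyphenoxy)benzene
Conditions: 17 (1.2 equiv), CuI (10 mol%), picolinic acid (20 mol%), K3PO4, DMSO, 90 °C, Ar
Reagents that add atoms: none
Why: Ullmann-type diaryl ether coupling with monovalent copper and picolinic acid tolerates 2,6-disubstituted phenols when the aryl iodide has no ortho substituent, as is the case for ring H.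

Step 12
Reactants: 18 ring G–H benzyl ether
Product: 19 3,4,5-trimethoxy-2-(3,4,5-trimethoxyphenoxy)phenol
Conditions: H2 (1 atm), 10% Pd/C, EtOAc–MeOH, rt
Reagents that add atoms: none
Why: Hydrogenolysis cleaves only the benzylic C–O bond and frees the outer oxygen of ring G.

Step 13
Reactants: 20 4-bromo-2-methoxyphenol
Product: 21 4-bromo-2-iodo-6-methoxyphenol
Conditions: NIS, TsOH (10 mol%), MeCN, rt
Reagents that add atoms: N-iodosuccinimide, O=C1CCC(=O)N1I
Why: Electrophilic aromatic iodination is directed ortho to the free hydroxyl because the para position is blocked by bromine.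

Step 14
Reactants: 21 4-bromo-2-iodo-6-methoxyphenol
Product: 22 5-bromo-1-iodo-2,3-dimethoxybenzene
Conditions: MeI, K2CO3, acetone, reflux
Reagents that add atoms: iodomethane, CI
Why: Williamson methylation of the phenol gives the ring F unit with two halogens of different reactivity.

Step 15
Reactants: 19 3,4,5-trimethoxy-2-(3,4,5-trimethoxyphenoxy)phenol; 22 5-bromo-1-iodo-2,3-dimethoxybenzene
Product: 23 5-bromo-1,2-dimethoxy-3-[3,4,5-trimethoxy-2-(3,4,5-trimethoxyphenoxy)phenoxy]benzene
Conditions: 22 (2 equiv), CuI (10 mol%), picolinic acid (20 mol%), K3PO4, DMSO, 80 °C, Ar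
Reagents that add atoms: none
Why: Ullmann-type coupling should take place at the C–I bond, which reacts with copper far faster than C–Br, so the unhindered bromide remains as the handle for the fragment union.

Step 16
Reactants: 16 ring C–D–E phenol; 23 ring F–G–H bromide
Product: 24 benzyl-protected ring C–H hexamer (16 arylated on its ring E hydroxyl by the 3,4-dimethoxy-5-[3,4,5-trimethoxy-2-(3,4,5-trimethoxyphenoxy)phenoxy]phenyl group of 23)
Conditions: 23 (1.2 equiv), CuI (20 mol%), picolinic acid (40 mol%), K3PO4, DMSO, 100 °C, Ar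
Reagents that add atoms: none
Why: Ullmann-type coupling joins a phenol with one ortho aryloxy group to an aryl bromide that has two ortho hydrogens, the least hindered ether bond of the target.

Step 17
Reactants: 24 benzyl-protected ring C–H hexamer
Product: 25 ring C–H hexamer phenol (24 with the ring C benzyloxy group replaced by hydroxyl)
Conditions: H2 (1 atm), 10% Pd/C, EtOAc–MeOH, rt
Reagents that add atoms: none
Why: Hydrogenolysis of the single benzyl ether frees the outer oxygen of ring C, and no halogen or other reducible group remains.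

Step 18
Reactants: 25 ring C–H hexamer phenol; 11 methyl bromoacetate
Product: 26 ring C–H hexamer aryloxyacetate (methyl 2-aryloxyacetate formed at the ring C hydroxyl of 25)
Conditions: K2CO3, DMF, rt
Reagents that add atoms: none
Why: Williamson alkylation of the only free phenol installs the two-carbon unit that becomes C4 and C5 of ring B.

Step 19
Reactants: 27 2,4,6-trimethoxybenzaldehyde
Product: 29 2,4,6-trimethoxyphenol, via aryl formate 28 (not isolated)
Conditions: mCPBA, CH2Cl2, 0 °C to rt; then K2CO3 (cat.), MeOH, rt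
Reagents that add atoms: mCPBA, OOC(=O)c1cccc(Cl)c1
Why: Baeyer–Villiger oxidation (Dakin type) of the electron-rich aldehyde with aryl migration, followed by formate methanolysis, gives the ring A phenol.

Step 20
Reactants: 29 2,4,6-trimethoxyphenol; 6 methyl but-2-ynoate
Product: 30 methyl (E)-3-(2,4,6-trimethoxyphenoxy)but-2-enoate
Conditions: 6 (1.5 equiv), K2CO3 (0.3 equiv), DMF, 80 °C
Reagents that add atoms: none
Why: The oxa-Michael addition of step 4 is repeated and places the doubly ortho-substituted ring A oxygen on the future C1 of ring B.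

Step 21
Reactants: 26 ring C–H hexamer aryloxyacetate; 30 methyl (E)-3-(2,4,6-trimethoxyphenoxy)but-2-enoate
Product: 32 ring A–H octamer nonadecamethyl ether with free 3,5-hydroxyls on ring B, via keto enoate 31 (not isolated)
Conditions: 30 (2.5 equiv), LiN(i-Pr)2 (2.5 equiv), THF, −78 °C; 26 (1 equiv), −78 to 0 °C; then NaOMe (6 equiv), MeOH, 60 °C; AcOH, H2O
Reagents that add atoms: none
Why: The Claisen–Dieckmann sequence of step 8 is repeated, the γ-lithio dienolate of 30 being acylated by ester 26 and the ring C aryloxy-bearing carbon of 31 closing 6-exo-trig onto the enoate ester, so that ring B and both of its hindered ethers arise without aryl–oxygen coupling.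

Step 22
Reactants: 32 ring A–H octamer nonadecamethyl ether
Product: 33 target octamer (CNP0309601.0)
Conditions: BBr3 (60 equiv), CH2Cl2, −78 °C to rt; MeOH, then H2O, Ar; Sephadex LH-20
Reagents that add atoms: none
Why: Lewis acid-mediated ether cleavage by BBr3 removes the 19 methyl groups by bromide attack at methyl carbon, whereas the seven diaryl ether bonds offer no carbon open to substitution and should survive.

**Compound list**

1 | 3,4,5-trimethoxyphenol | COc1cc(O)cc(OC)c1OC | starting material
2 | 6-hydroxy-2,3,4-trimethoxybenzaldehyde | O=Cc1c(O)cc(OC)c(OC)c1OC | intermediate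
3 | 6-(benzyloxy)-2,3,4-trimethoxybenzaldehyde | O=Cc1c(OCc2ccccc2)cc(OC)c(OC)c1OC | intermediate
4 | 6-(benzyloxy)-2,3,4-trimethoxyphenyl formate | O=COc1c(OCc2ccccc2)cc(OC)c(OC)c1OC | intermediate
5 | 6-(benzyloxy)-2,3,4-trimethoxyphenol | Oc1c(OCc2ccccc2)cc(OC)c(OC)c1OC | intermediate
6 | methyl but-2-ynoate | CC#CC(=O)OC | starting material
7 | methyl (E)-3-[6-(benzyloxy)-2,3,4-trimethoxyphenoxy]but-2-enoate | COC(=O)/C=C(\C)Oc1c(OCc2ccccc2)cc(OC)c(OC)c1OC | intermediate
8 | 2,3,4-trimethoxy-6-(methoxymethoxy)benzaldehyde | O=Cc1c(OCOC)cc(OC)c(OC)c1OC | intermediate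
9 | 2,3,4-trimethoxy-6-(methoxymethoxy)phenyl formate | O=COc1c(OCOC)cc(OC)c(OC)c1OC | intermediate
10 | 2,3,4-trimethoxy-6-(methoxymethoxy)phenol | Oc1c(OCOC)cc(OC)c(OC)c1OC | intermediate
11 | methyl bromoacetate | COC(=O)CBr | starting material
12 | methyl 2-[2,3,4-trimethoxy-6-(methoxymethoxy)phenoxy]acetate | COC(=O)COc1c(OCOC)cc(OC)c(OC)c1OC | intermediate
13 | methyl (E)-3-[6-(benzyloxy)-2,3,4-trimethoxyphenoxy]-5-oxo-6-[2,3,4-trimethoxy-6-(methoxymethoxy)phenoxy]hex-2-enoate | COC(=O)/C=C(\CC(=O)COc1c(OCOC)cc(OC)c(OC)c1OC)Oc1c(OCc2ccccc2)cc(OC)c(OC)c1OC | intermediate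
14 | 5-[6-(benzyloxy)-2,3,4-trimethoxyphenoxy]-2-[2,3,4-trimethoxy-6-(methoxymethoxy)phenoxy]benzene-1,3-diol (rings C–D–E) | Oc1cc(Oc2c(OCc3ccccc3)cc(OC)c(OC)c2OC)cc(O)c1Oc1c(OCOC)cc(OC)c(OC)c1OC | intermediate
15 | 1-(benzyloxy)-2-{3,5-dimethoxy-4-[2,3,4-trimethoxy-6-(methoxymethoxy)phenoxy]phenoxy}-3,4,5-trimethoxybenzene | COc1cc(Oc2c(OCc3ccccc3)cc(OC)c(OC)c2OC)cc(OC)c1Oc1c(OCOC)cc(OC)c(OC)c1OC | intermediate
16 | 2-{4-[6-(benzyloxy)-2,3,4-trimethoxyphenoxy]-2,6-dimethoxyphenoxy}-3,4,5-trimethoxyphenol | COc1cc(Oc2c(OCc3ccccc3)cc(OC)c(OC)c2OC)cc(OC)c1Oc1c(O)cc(OC)c(OC)c1OC | intermediate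
17 | 5-iodo-1,2,3-trimethoxybenzene | COc1cc(I)cc(OC)c1OC | starting material
18 | 1-(benzyloxy)-3,4,5-trimethoxy-2-(3,4,5-trimethoxyphenoxy)benzene | COc1cc(Oc2c(OCc3ccccc3)cc(OC)c(OC)c2OC)cc(OC)c1OC | intermediate
19 | 3,4,5-trimethoxy-2-(3,4,5-trimethoxyphenoxy)phenol | COc1cc(Oc2c(O)cc(OC)c(OC)c2OC)cc(OC)c1OC | intermediate
20 | 4-bromo-2-methoxyphenol | COc1cc(Br)ccc1O | starting material
21 | 4-bromo-2-iodo-6-methoxyphenol | COc1cc(Br)cc(I)c1O | intermediate
22 | 5-bromo-1-iodo-2,3-dimethoxybenzene | COc1cc(Br)cc(I)c1OC | intermediate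
23 | 5-bromo-1,2-dimethoxy-3-[3,4,5-trimethoxy-2-(3,4,5-trimethoxyphenoxy)phenoxy]benzene (rings F–G–H) | COc1cc(Br)cc(Oc2cc(OC)c(OC)c(OC)c2Oc2cc(OC)c(OC)c(OC)c2)c1OC | intermediate
24 | benzyl-protected ring C–H hexamer, all other oxygens methylated | COc1cc(Oc2c(OCc3ccccc3)cc(OC)c(OC)c2OC)cc(OC)c1Oc1c(Oc2cc(OC)c(OC)c(Oc3cc(OC)c(OC)c(OC)c3Oc3cc(OC)c(OC)c(OC)c3)c2)cc(OC)c(OC)c1OC | intermediate
25 | ring C–H hexamer with free outer hydroxyl on ring C | COc1cc(Oc2c(O)cc(OC)c(OC)c2OC)cc(OC)c1Oc1c(Oc2cc(OC)c(OC)c(Oc3cc(OC)c(OC)c(OC)c3Oc3cc(OC)c(OC)c(OC)c3)c2)cc(OC)c(OC)c1OC | intermediate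
26 | ring C–H hexamer, methyl aryloxyacetate on the outer oxygen of ring C | COc1cc(Oc2c(OCC(=O)OC)cc(OC)c(OC)c2OC)cc(OC)c1Oc1c(Oc2cc(OC)c(OC)c(Oc3cc(OC)c(OC)c(OC)c3Oc3cc(OC)c(OC)c(OC)c3)c2)cc(OC)c(OC)c1OC | intermediate
27 | 2,4,6-trimethoxybenzaldehyde | COc1cc(OC)c(C=O)c(OC)c1 | starting material
28 | 2,4,6-trimethoxyphenyl formate | COc1cc(OC)c(OC=O)c(OC)c1 | intermediate
29 | 2,4,6-trimethoxyphenol | COc1cc(OC)c(O)c(OC)c1 | intermediate
30 | methyl (E)-3-(2,4,6-trimethoxyphenoxy)but-2-enoate | COC(=O)/C=C(\C)Oc1c(OC)cc(OC)cc1OC | intermediate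
31 | methyl (E)-3-(2,4,6-trimethoxyphenoxy)-5-oxo-6-(ring C–H hexamer aryloxy)hex-2-enoate | COC(=O)/C=C(\CC(=O)COc1cc(OC)c(OC)c(OC)c1Oc1cc(OC)c(Oc2c(Oc3cc(OC)c(OC)c(Oc4cc(OC)c(OC)c(OC)c4Oc4cc(OC)c(OC)c(OC)c4)c3)cc(OC)c(OC)c2OC)c(OC)c1)Oc1c(OC)cc(OC)cc1OC | intermediate
32 | ring A–H octamer, nonadecamethyl ether with free 3,5-hydroxyls on ring B | COc1cc(OC)c(Oc2cc(O)c(Oc3cc(OC)c(OC)c(OC)c3Oc3cc(OC)c(Oc4c(Oc5cc(OC)c(OC)c(Oc6cc(OC)c(OC)c(OC)c6Oc6cc(OC)c(OC)c(OC)c6)c5)cc(OC)c(OC)c4OC)c(OC)c3)c(O)c2)c(OC)c1 | intermediate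
33 | CNP0309601.0, ring A–H octamer with 21 free hydroxyls | Oc1cc(O)c(Oc2cc(O)c(Oc3cc(O)c(O)c(O)c3Oc3cc(O)c(Oc4c(Oc5cc(O)c(O)c(Oc6cc(O)c(O)c(O)c6Oc6cc(O)c(O)c(O)c6)c5)cc(O)c(O)c4O)c(O)c3)c(O)c2)c(O)c1 | target

**Step count and risks**

Total: 22 steps. Longest linear sequence: 12 steps (1 → 2 → 3 → 5 → 7 → 14 → 15 → 16 → 24 → 25 → 26 → 32 → 33).

Steps most likely to fail:

1. Step 8. Three processes may divert it: proton transfer from 12 to the dienolate may outrun acylation, the tethered enolate may close through oxygen to a lactone, and methoxide may exchange the ring C aryloxy group at the enol ether carbon during the hot NaOMe stage. The fallback sets out from 12 and separates the two bond formations. Treatment of 12 with MeNH(OMe)·HCl and i-PrMgCl in THF at −20 °C should give N-methoxy-N-methyl-2-[2,3,4-trimethoxy-6-(methoxymethoxy)phenoxy]acetamide F1. Acylation of the lithium dienolate of 7 with F1 at −78 °C stops at the chelated adduct, so no alkoxide is present and keto enoate 13 can be isolated after a mild acidic work-up. Closing 13 with KOt-Bu in t-BuOH/THF at 60 °C, a base too hindered to add to the enol ether, comes back to the route at 14.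

2. Step 21. On the large ester 26, acylation may be slow (limited solubility at −78 °C, bulk next to the ester), so that enolisation of 26 or decay of the dienolate takes over and a late convergent intermediate is lost. The fallback sets out from 15 and folds ring B before the fragments are joined:
   - Hydrogenolysis (H2, Pd/C) gives the ring C–D–E phenol with the MOM group retained F2, and alkylation with 11 (K2CO3) gives its aryloxyacetate F3.
   - The Claisen–Dieckmann sequence with the dienolate of 30 passes through the pentamer keto enoate F4 to the ring A–E resorcinol F5.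
   - Methylation (MeI, K2CO3) gives the ring A–E MOM ether F6, and HCl in MeOH frees the ring E phenol F7.
   - Ullmann coupling with bromide 23 (CuI, picolinic acid, K3PO4, DMSO, 100 °C) gives the fully methylated octamer F8.
   - BBr3 cleavage of its 21 methyl ethers comes back to the route at 33.

3. Step 22. Nineteen ether cleavages must all reach completion, partly methylated products are hard to separate from the very polar polyphenol, and the free pyrogallol and phloroglucinol rings may be lost by air oxidation and irreversible adsorption during purification. The fallback sets out from 32 and adds a derivatise-and-release detour. After the BBr3 treatment the crude product is acetylated directly (Ac2O, pyridine, DMAP) to the henicosaacetate of the target F9, which is air-stable and can be purified on silica gel; fractions that still carry methyl ethers are returned to BBr3. Deacetylation with catalytic NaOMe in degassed MeOH, then neutralisation with an acidic resin, comes back to the route at 33.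

**Further compounds**

F1 | step 8 | N-methoxy-N-methyl-2-[2,3,4-trimethoxy-6-(methoxymethoxy)phenoxy]acetamide | CON(C)C(=O)COc1c(OCOC)cc(OC)c(OC)c1OC
F2 | step 21 | ring C–D–E phenol with MOM retained (15 without benzyl) | COc1cc(Oc2c(O)cc(OC)c(OC)c2OC)cc(OC)c1Oc1c(OCOC)cc(OC)c(OC)c1OC
F3 | step 21 | methyl aryloxyacetate of F2 at the ring C oxygen | COc1cc(Oc2c(OCC(=O)OC)cc(OC)c(OC)c2OC)cc(OC)c1Oc1c(OCOC)cc(OC)c(OC)c1OC
F4 | step 21 | pentamer keto enoate from F3 and 30 | COC(=O)/C=C(\CC(=O)COc1cc(OC)c(OC)c(OC)c1Oc1cc(OC)c(Oc2c(OCOC)cc(OC)c(OC)c2OC)c(OC)c1)Oc1c(OC)cc(OC)cc1OC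
F5 | step 21 | ring A–E resorcinol (free ring B diol, MOM on ring E) | COc1cc(OC)c(Oc2cc(O)c(Oc3cc(OC)c(OC)c(OC)c3Oc3cc(OC)c(Oc4c(OCOC)cc(OC)c(OC)c4OC)c(OC)c3)c(O)c2)c(OC)c1
F6 | step 21 | ring A–E MOM ether with ring B methylated | COc1cc(OC)c(Oc2cc(OC)c(Oc3cc(OC)c(OC)c(OC)c3Oc3cc(OC)c(Oc4c(OCOC)cc(OC)c(OC)c4OC)c(OC)c3)c(OC)c2)c(OC)c1
F7 | step 21 | ring A–E pentamer with free outer hydroxyl on ring E | COc1cc(OC)c(Oc2cc(OC)c(Oc3cc(OC)c(OC)c(OC)c3Oc3cc(OC)c(Oc4c(O)cc(OC)c(OC)c4OC)c(OC)c3)c(OC)c2)c(OC)c1
F8 | step 21 | fully methylated ring A–H octamer (21 methyl ethers) | COc1cc(OC)c(Oc2cc(OC)c(Oc3cc(OC)c(OC)c(OC)c3Oc3cc(OC)c(Oc4c(Oc5cc(OC)c(OC)c(Oc6cc(OC)c(OC)c(OC)c6Oc6cc(OC)c(OC)c(OC)c6)c5)cc(OC)c(OC)c4OC)c(OC)c3)c(OC)c2)c(OC)c1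
F9 | step 22 | henicosaacetate of the target | CC(=O)Oc1cc(OC(C)=O)c(Oc2cc(OC(C)=O)c(Oc3cc(OC(C)=O)c(OC(C)=O)c(OC(C)=O)c3Oc3cc(OC(C)=O)c(Oc4c(Oc5cc(OC(C)=O)c(OC(C)=O)c(Oc6cc(OC(C)=O)c(OC(C)=O)c(OC(C)=O)c6Oc6cc(OC(C)=O)c(OC(C)=O)c(OC(C)=O)c6)c5)cc(OC(C)=O)c(OC(C)=O)c4OC(C)=O)c(OC(C)=O)c3)c(OC(C)=O)c2)c(OC(C)=O)c1
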